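The quinone ring is cut into three pieces: C1 with C2=C3 (bearing OMe and the unsubstituted indole, ring A) as a chromium methoxy(alkenyl)carbene, C5≡C6 (bearing OMe and the 7-prenylindole, ring B) as an ynol ether, and C4 as a CO ligand. One Dötz benzannulation forms C1–C6, C4–C5 and C3–C4 and delivers the hexasubstituted benzene ring with oxygen on C1 and C4 para to each other, the latent quinone carbonyls, and with the C2 and C5 methoxy groups already in place. The carbene is prepared stereodefined, indolyl trans to the carbene carbon, from a (Z)-enol ether; both indole nitrogens are silylated. One batch of chloro(methoxyethynyl)zinc supplies both ynol ethers. Oxidative demethylation and desilylation complete the synthesis.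

Key step: step 9

Remarks on the chemistry (assumptions):
- Numbering used throughout: quinone C1(=O), C2(OMe), C3 (indol-3-yl, ring A), C4(=O), C5(OMe), C6 (7-prenylindol-3-yl, ring B). The target has no stereocentre; the only stereo-element of the route, the C2=C3 geometry of the carbene, disappears on aromatisation.
- The ring B nitrogen carries tert-butyldimethylsilyl, not triisopropylsilyl: a triisopropylsilyl group on N1 would be pressed against the C7 prenyl group and should be hard to introduce. Ring A carries triisopropylsilyl, which screens C2–H in step 8. Both come off together in step 11.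
- The enol ether for the carbene is made by cis-hydrogenation of an ynol ether and not by olefination, so that a single alkene isomer enters the lithiation.
- Lithium methoxyacetylide is assumed to be generated from chloroacetaldehyde dimethyl acetal without isolating methoxyacetylene. A methyl ynol ether is chosen because it cannot fragment by retro-ene reaction on warming.
- The zinc acetylide 11 is assumed to keep for some hours as a THF solution at 0 °C under argon. Step 4 is therefore run once, when iodides 3 and 8 are both in hand, and its solution is divided between steps 5 and 6 on the same day.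

Step 1
Reactants: 1 indole
Product: 3 3-iodo-1-(triisopropylsilyl)indole, via 1-(triisopropylsilyl)indole 2 (not isolated)
Conditions: n-BuLi, THF, −78 °C; i-Pr3SiCl, −78 → 0 °C; then N-iodosuccinimide, −78 °C → rt
Reagents that add atoms: chlorotriisopropylsilane CC(C)[Si](Cl)(C(C)C)C(C)C; N-iodosuccinimide O=C1CCC(=O)N1I
Why: N-lithiation and N-silylation followed by electrophilic aromatic iodination at the enamine-like C3 of the N-silylindole, a one-flask protection–halogenation sequence well known for N-silylindoles, the bulky silyl group keeping the electrophile away from C2.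

Step 2
Reactants: 4 7-bromoindole; 5 tributyl(3-methylbut-2-enyl)stannane
Product: 6 7-(3-methylbut-2-enyl)indole
Conditions: Pd(PPh3)4 (5 mol %), DMF, 100 °C
Reagents that add atoms: none
Why: Stille coupling in which oxidative addition of the aryl bromide to zerovalent palladium, transfer of the allyl group from tin and reductive elimination at the less hindered primary terminus of the allylpalladium intermediate should give the linear prenyl arene, the free N–H being tolerated.

Step 3
Reactants: 6 7-(3-methylbut-2-enyl)indole
Product: 8 1-(tert-butyldimethylsilyl)-3-iodo-7-(3-methylbut-2-enyl)indole, via 1-(tert-butyldimethylsilyl)-7-(3-methylbut-2-enyl)indole 7 (not isolated)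
Conditions: n-BuLi, THF, −78 °C; t-BuMe2SiCl, 0 °C → rt; then N-iodosuccinimide, −78 → 0 °C
Reagents that add atoms: tert-butylchlorodimethylsilane CC(C)(C)[Si](C)(C)Cl; N-iodosuccinimide O=C1CCC(=O)N1I
Why: The same one-flask N-silylation and C3 iodination as in step 1, the smaller tert-butyldimethylsilyl group fitting next to the C7 substituent and C3 of the N-silylindole being far more nucleophilic toward N-iodosuccinimide than the trisubstituted prenyl alkene.

Step 4
Reactants: 9 chloroacetaldehyde dimethyl acetal
Product: 11 chloro(methoxyethynyl)zinc, via lithium methoxyacetylide 10 (not isolated)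
Conditions: Et2NH (3.3 equiv), n-BuLi (3.2 equiv), THF, 0 °C; 9, 0 °C, 2 h; ZnCl2 (2 equiv), THF, 0 °C; solution kept at 0 °C under argon and divided between steps 5 and 6
Reagents that add atoms: zinc dichloride Cl[Zn]Cl
Why: Lithium diethylamide acts three times on the chloroacetal (elimination of methanol, elimination of HCl and deprotonation of the methoxyacetylene formed, the known base-induced double elimination of chloroacetaldehyde acetals), and lithium-to-zinc transmetalation then gives the less basic alkynylzinc chloride, the second equivalent of ZnCl2 binding lithium methoxide and amine.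

Step 5
Reactants: 3 3-iodo-1-(triisopropylsilyl)indole; 11 chloro(methoxyethynyl)zinc
Product: 12 3-(methoxyethynyl)-1-(triisopropylsilyl)indole
Conditions: 11 (1.5 equiv, THF solution from step 4), Pd(PPh3)4 (5 mol %), THF, rt; NaHCO3 work-up, Et3N-treated silica
Reagents that add atoms: none
Why: Negishi alkynylation, established for alkoxyethynylzinc halides and aryl iodides, in which the zinc acetylide couples with the aryl iodide under zerovalent palladium catalysis, the N–Si bond being left alone because methoxide and amine are held on zinc.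

Step 6
Reactants: 8 1-(tert-butyldimethylsilyl)-3-iodo-7-(3-methylbut-2-enyl)indole; 11 chloro(methoxyethynyl)zinc
Product: 13 1-(tert-butyldimethylsilyl)-3-(methoxyethynyl)-7-(3-methylbut-2-enyl)indole
Conditions: 11 (1.5 equiv, THF solution from step 4), Pd(PPh3)4 (5 mol %), THF, rt; NaHCO3 work-up, Et3N-treated silica
Reagents that add atoms: none
Why: Negishi alkynylation as in step 5, the prenyl alkene and the N-silyl group being inert to the zinc acetylide and to zerovalent palladium at room temperature.

Step 7
Reactants: 12 3-(methoxyethynyl)-1-(triisopropylsilyl)indole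
Product: 14 (Z)-3-(2-methoxyethenyl)-1-(triisopropylsilyl)indole
Conditions: H2 (1 atm), Pd on CaCO3 poisoned with Pb(OAc)2 (Lindlar catalyst), quinoline, EtOAc/hexane, rt
Reagents that add atoms: none
Why: Lindlar semi-hydrogenation, in which syn delivery of H2 on the poisoned palladium surface gives the cis alkene with indolyl and OMe on the same side, as in the classical partial hydrogenation of alkoxyalkynes to (Z)-enol ethers.

Step 8
Reactants: 14 (Z)-3-(2-methoxyethenyl)-1-(triisopropylsilyl)indole; 15 chromium hexacarbonyl
Product: 18 pentacarbonyl{methoxy[(Z)-1-methoxy-2-(1-triisopropylsilylindol-3-yl)ethenyl]carbene}chromium (indolyl trans to the carbene carbon), via (Z)-1-methoxy-2-(1-triisopropylsilylindol-3-yl)ethenyllithium 16 (not isolated), via lithium pentacarbonyl[(Z)-2-methoxy-3-(1-triisopropylsilylindol-3-yl)prop-2-enoyl]chromate 17 (not isolated)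
Conditions: t-BuLi, THF, −78 → −30 °C; Cr(CO)6, −78 °C → rt; solvent exchange; Me3OBF4, CH2Cl2, 0 °C
Reagents that add atoms: trimethyloxonium tetrafluoroborate C[O+](C)C.F[B-](F)(F)F
Why: Fischer carbene synthesis in which t-BuLi removes the vinylic hydrogen α to oxygen with retention (as for dihydropyran and glycals, C2–H of the indole being screened by the triisopropylsilyl group), the vinyllithium adds to a CO ligand of Cr(CO)6 and the acylchromate is O-methylated by the oxonium salt, so that lithium and then the carbene carbon end up trans to the indolyl group.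

Step 9
Reactants: 18 pentacarbonyl{methoxy[(Z)-1-methoxy-2-(1-triisopropylsilylindol-3-yl)ethenyl]carbene}chromium; 13 1-(tert-butyldimethylsilyl)-3-(methoxyethynyl)-7-(3-methylbut-2-enyl)indole (1.3 equiv)
Product: 19 3-[1-(tert-butyldimethylsilyl)-7-(3-methylbut-2-enyl)indol-3-yl]-2,4,5-trimethoxy-6-[1-(triisopropylsilyl)indol-3-yl]phenol
Conditions: THF (0.05 M, degassed), 50 °C, argon; then air, rt
Reagents that add atoms: none
Why: Dötz benzannulation: thermal loss of one CO from 18 lets the ynol ether bind and insert into the Cr=C1 bond, CO then inserts at the new carbene carbon C5 to give a chromium-bound dienylketene (ketene carbon C4), which closes between C4 and the vinyl terminus C3 and tautomerizes to the phenol. The closest known cases are benzannulations of α-alkoxyalkenyl carbene complexes (dihydropyranyl- and glycal-derived) with alkynes. The one ring formed, the benzene ring C1–C6, is assembled in a [3+2+1] sense and its last bond C3–C4 is made by 6π electrocyclization of the dienylketene; no stereocentre is created, and the C2=C3 geometry, set with the indolyl group on the outside so that the closing terminus is unhindered, vanishes on aromatization. The step needs one orientation of insertion, the indolyl-bearing C6 on C1 and the methoxy-bearing C5 on C4, against the usual steric preference. This is secured by the polarization of the ynol ether: its carbon β to oxygen (C6) is nucleophilic and attacks the electrophilic carbene carbon, while the methoxy group stabilizes the new carbene centre at C5, the donor-directed insertion known for ynamines and alkoxyacetylenes. The para relation of the C1 methoxy group and the C4 hydroxyl, the later quinone axis, follows from the mechanism.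

Step 10
Reactants: 19 3-[1-(tert-butyldimethylsilyl)-7-(3-methylbut-2-enyl)indol-3-yl]-2,4,5-trimethoxy-6-[1-(triisopropylsilyl)indol-3-yl]phenol
Product: 20 2,5-dimethoxy-3-[1-(triisopropylsilyl)indol-3-yl]-6-[1-(tert-butyldimethylsilyl)-7-(3-methylbut-2-enyl)indol-3-yl]cyclohexa-2,5-diene-1,4-dione
Conditions: (NH4)2Ce(NO3)6 (2.5 equiv), MeCN/H2O, 0 °C, 10 min
Reagents that add atoms: water O
Why: Oxidative demethylation of a 4-methoxyphenol, in which tetravalent cerium removes two electrons, water adds to the resulting oxocarbenium carbon C1 and methanol is expelled to give the para-quinone with carbonyls at C1 and C4, which should be much faster than any attack on the N-silylindoles or the prenyl alkene at 0 °C.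

Step 11
Reactants: 20 2,5-dimethoxy-3-[1-(triisopropylsilyl)indol-3-yl]-6-[1-(tert-butyldimethylsilyl)-7-(3-methylbut-2-enyl)indol-3-yl]cyclohexa-2,5-diene-1,4-dione
Product: 21 3-(1H-indol-3-yl)-2,5-dimethoxy-6-[7-(3-methylbut-2-enyl)-1H-indol-3-yl]cyclohexa-2,5-diene-1,4-dione (CNP0256613.0)
Conditions: Bu4NF, AcOH, THF, 0 °C
Reagents that add atoms: none
Why: Fluoride-induced cleavage of both N–Si bonds (desilylation), buffered with acetic acid so that each indolide is protonated at once and the vinylogous ester methoxy groups at C2 and C5 of the quinone do not meet free hydroxide or alkoxide.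

Compound list
1 | indole | c1ccc2[nH]ccc2c1 | starting material
2 | 1-(triisopropylsilyl)indole | CC(C)[Si](C(C)C)(C(C)C)n1ccc2ccccc12 | intermediate
3 | 3-iodo-1-(triisopropylsilyl)indole | CC(C)[Si](C(C)C)(C(C)C)n1cc(I)c2ccccc12 | intermediate
4 | 7-bromoindole | Brc1cccc2cc[nH]c12 | starting material
5 | tributyl(3-methylbut-2-enyl)stannane | CCCC[Sn](CCCC)(CCCC)CC=C(C)C | starting material
6 | 7-(3-methylbut-2-enyl)indole | CC(C)=CCc1cccc2cc[nH]c12 | intermediate
7 | 1-(tert-butyldimethylsilyl)-7-(3-methylbut-2-enyl)indole | CC(C)=CCc1cccc2ccn([Si](C)(C)C(C)(C)C)c12 | intermediate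
8 | 1-(tert-butyldimethylsilyl)-3-iodo-7-(3-methylbut-2-enyl)indole | CC(C)=CCc1cccc2c(I)cn([Si](C)(C)C(C)(C)C)c12 | intermediate
9 | chloroacetaldehyde dimethyl acetal | COC(CCl)OC | starting material
10 | lithium methoxyacetylide | COC#C[Li] | intermediate
11 | chloro(methoxyethynyl)zinc | COC#C[Zn]Cl | intermediate
12 | 3-(methoxyethynyl)-1-(triisopropylsilyl)indole | COC#Cc1cn([Si](C(C)C)(C(C)C)C(C)C)c2ccccc12 | intermediate
13 | 1-(tert-butyldimethylsilyl)-3-(methoxyethynyl)-7-(3-methylbut-2-enyl)indole | COC#Cc1cn([Si](C)(C)C(C)(C)C)c2c(CC=C(C)C)cccc12 | intermediate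
14 | (Z)-3-(2-methoxyethenyl)-1-(triisopropylsilyl)indole | CO/C=C\c1cn([Si](C(C)C)(C(C)C)C(C)C)c2ccccc12 | intermediate
15 | chromium hexacarbonyl | O=C=[Cr](=C=O)(=C=O)(=C=O)(=C=O)=C=O | starting material
16 | (Z)-1-methoxy-2-(1-triisopropylsilylindol-3-yl)ethenyllithium (lithium trans to indolyl) | CO/C([Li])=C\c1cn([Si](C(C)C)(C(C)C)C(C)C)c2ccccc12 | intermediate
17 | lithium pentacarbonyl[(Z)-2-methoxy-3-(1-triisopropylsilylindol-3-yl)prop-2-enoyl]chromate | [Li+].[O-]C(=[Cr](=C=O)(=C=O)(=C=O)(=C=O)=C=O)/C(OC)=C/c1cn([Si](C(C)C)(C(C)C)C(C)C)c2ccccc12 | intermediate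
18 | pentacarbonyl{methoxy[(Z)-1-methoxy-2-(1-triisopropylsilylindol-3-yl)ethenyl]carbene}chromium (indolyl trans to the carbene carbon) | COC(=[Cr](=C=O)(=C=O)(=C=O)(=C=O)=C=O)/C(OC)=C/c1cn([Si](C(C)C)(C(C)C)C(C)C)c2ccccc12 | intermediate
19 | 3-[1-(tert-butyldimethylsilyl)-7-(3-methylbut-2-enyl)indol-3-yl]-2,4,5-trimethoxy-6-[1-(triisopropylsilyl)indol-3-yl]phenol | COc1c(c2cn([Si](C)(C)C(C)(C)C)c3c(CC=C(C)C)cccc23)c(OC)c(O)c(c2cn([Si](C(C)C)(C(C)C)C(C)C)c3ccccc23)c1OC | intermediate
20 | 2,5-dimethoxy-3-[1-(triisopropylsilyl)indol-3-yl]-6-[1-(tert-butyldimethylsilyl)-7-(3-methylbut-2-enyl)indol-3-yl]cyclohexa-2,5-diene-1,4-dione | COC1=C(c2cn([Si](C(C)C)(C(C)C)C(C)C)c3ccccc23)C(=O)C(OC)=C(c2cn([Si](C)(C)C(C)(C)C)c3c(CC=C(C)C)cccc23)C1=O | intermediate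
21 | 3-(1H-indol-3-yl)-2,5-dimethoxy-6-[7-(3-methylbut-2-enyl)-1H-indol-3-yl]cyclohexa-2,5-diene-1,4-dione | COC1=C(c2c[nH]c3ccccc23)C(=O)C(OC)=C(c2c[nH]c3c(CC=C(C)C)cccc23)C1=O | target

Total step count: 11
Longest linear sequence: 7 steps (steps 1, 5, 7, 8, 9, 10, 11)

Steps most likely to fail

1. Step 9. The alkyne may insert the other way round (steric instead of electronic control, which would place the methoxy group on C6 and the ring B indole on C5). CO insertion at the oxygen-stabilized carbene centre may also lag, so that the chain stalls at the open dienylcarbene or closes to a five-membered ring without CO. Fallback (the quinone is assembled by acid-promoted addition of the indoles to a haloquinone instead of by benzannulation): it sets out from 1 and 6 and comes back at 21. Indole 1 is added to 2,5-dichlorocyclohexa-2,5-diene-1,4-dione under acid catalysis (HCl, THF) with reoxidation by DDQ, which should give 2,5-dichloro-3-(1H-indol-3-yl)cyclohexa-2,5-diene-1,4-dione F1. Addition of 6 at the remaining C–H position (AcOH, then Ag2CO3 on Celite) should give 2,5-dichloro-3-(1H-indol-3-yl)-6-[7-(3-methylbut-2-enyl)-1H-indol-3-yl]cyclohexa-2,5-diene-1,4-dione F2. Both chlorides are displaced with NaOH in aqueous MeOH to give 2,5-dihydroxy-3-(1H-indol-3-yl)-6-[7-(3-methylbut-2-enyl)-1H-indol-3-yl]cyclohexa-2,5-diene-1,4-dione F3, and O-methylation of the two acidic hydroxyls with Me3SiCHN2 in MeOH/toluene should give 21.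

2. Step 8. Deprotonation may take place at the wrong site (the vinylic hydrogen next to the indole or indole C2–H), or the α-lithiated enol ether may lose methoxide and rearrange before it is trapped by Cr(CO)6. Fallback (the acylchromate is made by acylation of the pentacarbonylchromate dianion instead of by organolithium addition, and the alkene geometry comes from an olefination): it sets out from 3 and comes back at 18. Iodine–lithium exchange on 3 (t-BuLi, THF, −78 °C) and quenching with DMF should give 1-(triisopropylsilyl)indole-3-carbaldehyde F4. Horner–Wadsworth–Emmons reaction with methyl 2-(dimethoxyphosphoryl)-2-methoxyacetate (NaH, THF) should give methyl (Z)-2-methoxy-3-(1-triisopropylsilylindol-3-yl)prop-2-enoate F5, with the indolyl group trans to the ester. Neutral ester cleavage with Me3SnOH (1,2-dichloroethane, 80 °C) should give (Z)-2-methoxy-3-(1-triisopropylsilylindol-3-yl)prop-2-enoic acid F6, and 1-chloro-N,N,2-trimethylprop-1-en-1-amine in CH2Cl2 the acid chloride (Z)-2-methoxy-3-(1-triisopropylsilylindol-3-yl)prop-2-enoyl chloride F7. Addition of F7 to K2Cr(CO)5 (from 15 and potassium graphite KC8, THF, −78 °C) should give potassium pentacarbonyl[(Z)-2-methoxy-3-(1-triisopropylsilylindol-3-yl)prop-2-enoyl]chromate F8, which Me3OBF4 methylates on oxygen to 18.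

3. Step 6. The zinc acetylide may decompose before it couples, the N-silyl group may be lost to alkoxide, or the electron-rich ynol ether may be hydrated during coupling and work-up. Fallback (the triple bond is made by elimination from an enol triflate instead of by cross-coupling): it sets out from 8 and comes back at 13. Iodine–lithium exchange on 8 (t-BuLi, THF, −78 °C) and acylation with N,2-dimethoxy-N-methylacetamide should give 1-[1-(tert-butyldimethylsilyl)-7-(3-methylbut-2-enyl)indol-3-yl]-2-methoxyethanone F9. Enolization with KN(SiMe3)2 and trapping with PhNTf2 (THF, −78 °C) should give (Z)-1-[1-(tert-butyldimethylsilyl)-7-(3-methylbut-2-enyl)indol-3-yl]-2-methoxyethenyl trifluoromethanesulfonate F10. A second equivalent of KN(SiMe3)2 (−78 → 0 °C) removes the vinylic hydrogen trans to the triflate, and anti elimination should give 13.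

Further compounds
F1 | step 9 | 2,5-dichloro-3-(1H-indol-3-yl)cyclohexa-2,5-diene-1,4-dione | O=C1C=C(Cl)C(=O)C(c2c[nH]c3ccccc23)=C1Cl
F2 | step 9 | 2,5-dichloro-3-(1H-indol-3-yl)-6-[7-(3-methylbut-2-enyl)-1H-indol-3-yl]cyclohexa-2,5-diene-1,4-dione | O=C1C(c2c[nH]c3c(CC=C(C)C)cccc23)=C(Cl)C(=O)C(c2c[nH]c3ccccc23)=C1Cl
F3 | step 9 | 2,5-dihydroxy-3-(1H-indol-3-yl)-6-[7-(3-methylbut-2-enyl)-1H-indol-3-yl]cyclohexa-2,5-diene-1,4-dione | O=C1C(c2c[nH]c3c(CC=C(C)C)cccc23)=C(O)C(=O)C(c2c[nH]c3ccccc23)=C1O
F4 | step 8 | 1-(triisopropylsilyl)indole-3-carbaldehyde | O=Cc1cn([Si](C(C)C)(C(C)C)C(C)C)c2ccccc12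
F5 | step 8 | methyl (Z)-2-methoxy-3-(1-triisopropylsilylindol-3-yl)prop-2-enoate | COC(=O)/C(OC)=C/c1cn([Si](C(C)C)(C(C)C)C(C)C)c2ccccc12
F6 | step 8 | (Z)-2-methoxy-3-(1-triisopropylsilylindol-3-yl)prop-2-enoic acid | OC(=O)/C(OC)=C/c1cn([Si](C(C)C)(C(C)C)C(C)C)c2ccccc12
F7 | step 8 | (Z)-2-methoxy-3-(1-triisopropylsilylindol-3-yl)prop-2-enoyl chloride | O=C(Cl)/C(OC)=C/c1cn([Si](C(C)C)(C(C)C)C(C)C)c2ccccc12
F8 | step 8 | potassium pentacarbonyl[(Z)-2-methoxy-3-(1-triisopropylsilylindol-3-yl)prop-2-enoyl]chromate | [K+].[O-]C(=[Cr](=C=O)(=C=O)(=C=O)(=C=O)=C=O)/C(OC)=C/c1cn([Si](C(C)C)(C(C)C)C(C)C)c2ccccc12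
F9 | step 6 | 1-[1-(tert-butyldimethylsilyl)-7-(3-methylbut-2-enyl)indol-3-yl]-2-methoxyethanone | COCC(=O)c1cn([Si](C)(C)C(C)(C)C)c2c(CC=C(C)C)cccc12
F10 | step 6 | (Z)-1-[1-(tert-butyldimethylsilyl)-7-(3-methylbut-2-enyl)indol-3-yl]-2-methoxyethenyl trifluoromethanesulfonate | CO/C=C(\OS(=O)(=O)C(F)(F)F)c1cn([Si](C)(C)C(C)(C)C)c2c(CC=C(C)C)cccc12
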